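**Plan**

1. Labels (squalene-type, used throughout): oxepane O–C2(Me2)–C3(=O)–C4–C5–C6(Me)–C7(H)–O; cyclohexane C6–C7–C8–C9–C10(Me)(OH)–C11(H); linker C12–C13; seven-membered ring C14(H)–C15(=CH2)–C16(=O)–C17–C18(H)–C22(H)–C23(Me2); cyclopentane C18–C19(Me)(OH)–C20–C21–C22.
2. Cuts, in order: the C15 methylidene and C14–H (back to a cycloheptenone); C13–C14 (alkyllithium plus vinylogous ester); in the right half the oxepane bond O–C2 and the ring bond C6–C11 together, back to an acyclic diepoxide carrying a silyl enol ether; the left half back through a cycloheptane-1,3-dione and a bicyclo[3.3.0]octanone to (S)-linalool.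
3. Enabling feature: the oxepane oxygen bridges the gem-dimethyl carbon C2 and the ring-fusion CH C7, and C7 is bonded trans to the methyl-bearing quaternary C6, so O/C7/C6 are the remnant of an E-trisubstituted epoxide opened at its tertiary carbon; C3 can be carried as an alcohol (a second epoxide) and C10, next to C11, as a ketone (enol ether nucleophile), so one epoxide-opening cascade closes both rings.
4. Forward: right half, geranyl bromide → ketophosphonate → E-enone → Shi diepoxide → Z-enol silane → cascade (oxepane, then cyclohexanone) → MeMgBr at C10 → iodide; left half, RCM cyclopentene → Ireland–Claisen (C22–C23) → diazoketone cyclopropanation and opening (C17–C18, C19–O) → two-carbon expansion to the seven-membered ring; then union, reductive α-methylenation, desilylation, C3 oxidation.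
5. Stereochemistry: C3, C6, C7 from Shi epoxidation (C6 inverted in the cascade); C11 from the chair closure and equilibration; C10 from equatorial Grignard attack; C22 by suprafacial transfer from the linalool carbinol centre; C18 and C19 from the tethered cyclopropanation and its opening with inversion; C14 from hydride delivery to the convex face.

Key step: step 5

Remark: the C3 carbinol configuration delivered by the epoxide is irrelevant because C3 ends as a ketone; commercial (S)-(+)-linalool is assumed to be of high enantiomeric purity.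

**Route**

Step 1
Reactants: 1 geranyl bromide; 2 dimethyl (2-oxopropyl)phosphonate
Product: 3 dimethyl [(5E)-6,10-dimethyl-2-oxoundeca-5,9-dien-1-yl]phosphonate
Conditions: 2, NaH, THF, 0 °C; n-BuLi, 0 °C; then 1, 0 °C → rt
Reagents that add atoms: none
Why: γ-Alkylation of the β-ketophosphonate dianion (the more basic terminal carbanion reacts) by the allylic bromide extends the chain and leaves the E-alkene untouched.

Step 2
Reactants: 3 ketophosphonate; 4 (benzyloxy)acetaldehyde
Product: 5 (2E,7E)-1-(benzyloxy)-8,12-dimethyltrideca-2,7,11-trien-4-one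
Conditions: LiCl, i-Pr2NEt, MeCN, rt
Reagents that add atoms: none
Why: Horner–Wadsworth–Emmons olefination under mild LiCl/amine conditions should give the E-enone and tolerates the α-alkoxy aldehyde.

Step 3
Reactants: 5 trienone
Product: 6 (2E,7R,8R,11R)-1-(benzyloxy)-7,8:11,12-diepoxy-8,12-dimethyltridec-2-en-4-one
Conditions: Shi ketone (D-fructose-derived, 30 mol %), KHSO5 (as Oxone), K2CO3, Bu4NHSO4, MeCN/CH2(OMe)2/aq. borate buffer, 0 °C
Reagents that add atoms: potassium peroxymonosulfate, [K+].[O-]S(=O)(=O)OO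
Why: Shi asymmetric epoxidation: the chiral dioxirane epoxidises both electron-rich E-trisubstituted alkenes through the spiro transition state (R at each epoxide carbon) and leaves the electron-poor enone alone.

Step 4
Reactants: 6 diepoxy enone
Product: 7 triethylsilyl (Z)-enol ether of the C10 ketone (C10=C11)
Conditions: RhCl(PPh3)3 (2 mol %), Et3SiH, benzene, 50 °C
Reagents that add atoms: triethylsilane, CC[SiH](CC)CC
Why: Rhodium-catalysed 1,4-hydrosilylation of the s-cis enone gives the enol silane regiospecifically toward C11 and mainly as the Z isomer, which deprotonation of the unsymmetrical ketone could not do.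

Step 5
Reactants: 7 diepoxy enol silane
Product: 9 (3R,5aR,6R,9aR)-6-[2-(benzyloxy)ethyl]-3-hydroxy-2,2,5a-trimethyl-3,4,5,5a,6,8,9,9a-octahydro-1-benzoxepin-7(2H)-one, via trimethylsilyl ether 8 (not isolated)
Conditions: TMSOTf (1.2 equiv), 2,6-di-tert-butyl-4-methylpyridine, CH2Cl2, −78 °C; then K2CO3, MeOH, 0 °C
Reagents that add atoms: none
Why: TMSOTf silylates the terminal epoxide, whose tertiary carbon C2 is opened by the oxygen of the C6–C7 epoxide to give a bicyclic epoxonium ion; the enol ether carbon C11 then attacks the tertiary carbon C6 of that ion with inversion, and loss of the silyl group from the oxocarbenium ion releases the C10 ketone. The closest known reaction type is the silyl-triflate-promoted tandem oxa- and carbacyclisation of polyepoxides terminated by an enol silane, a biomimetic epoxide-opening polyene cyclisation. The oxepane closes in the endo mode (oxygen attacks the distal tertiary epoxide carbon, seven-membered ring after C6–O cleavage) and the cyclohexanone by 6-endo opening at C6 through a chair transition state. C6 and C7 come from the Shi epoxide (inversion at C6, retention at C7, hence the trans ring fusion), C3 is carried over from the terminal epoxide, and C11 is set by the chair with the Z-enol ether (side chain equatorial), the carbonate/methanol treatment equilibrating any axial epimer while it cleaves the silyl ether. The step needs endo over exo opening at both epoxides and C- over O-alkylation of the enol ether; the methyl groups on C2 and C6 (cation-stabilising tertiary carbons), the three-atom tether from C7 to the enol ether and the hindered pyridine buffer should secure this.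

Step 6
Reactants: 9 hydroxy ketone
Product: 10 (3R,5aR,6R,7S,9aR)-6-[2-(benzyloxy)ethyl]-2,2,5a,7-tetramethyldecahydro-1-benzoxepine-3,7-diol
Conditions: MeMgBr (4 equiv), CeCl3, THF, −78 → 0 °C
Reagents that add atoms: methylmagnesium bromide, C[Mg]Br
Why: Organocerium 1,2-addition; the axial methyl on C6 blocks the axial trajectory at C10, so methyl should enter equatorially and leave the C10 hydroxyl axial, cis to the C6 methyl as in the target.

Step 7
Reactants: 10 diol
Product: 11 bis(triethylsilyl) ether of 10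
Conditions: TESOTf, 2,6-lutidine, CH2Cl2, 0 °C → rt
Reagents that add atoms: triethylsilyl trifluoromethanesulfonate, CC[Si](CC)(CC)OS(=O)(=O)C(F)(F)F
Why: Silyl triflate silylation protects both hydroxyls, the tertiary one so that it cannot close a tetrahydrofuran onto C13 once C13 is activated.

Step 8
Reactants: 11 benzyl ether
Product: 12 2-[(3R,5aR,6R,7S,9aR)-2,2,5a,7-tetramethyl-3,7-bis(triethylsilyloxy)decahydro-1-benzoxepin-6-yl]ethanol
Conditions: H2 (1 atm), Pd/C, EtOAc, rt
Reagents that add atoms: none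
Why: Hydrogenolysis of the benzyl ether; the molecule has no other reducible group and triethylsilyl ethers survive in ethyl acetate.

Step 9
Reactants: 12 primary alcohol
Product: 13 (3R,5aR,6R,7S,9aR)-6-(2-iodoethyl)-2,2,5a,7-tetramethyl-3,7-bis(triethylsilyloxy)decahydro-1-benzoxepine
Conditions: I2, PPh3, imidazole, CH2Cl2, 0 °C
Reagents that add atoms: iodine, II
Why: Appel-type iodination of the primary alcohol through its alkoxyphosphonium ion.

Step 10
Reactants: 14 (S)-(+)-linalool
Product: 16 (1S)-1-methylcyclopent-2-en-1-yl 2-methylpropanoate, via cyclopentenol 15 (not isolated)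
Conditions: second-generation Grubbs catalyst (1 mol %), CH2Cl2, 40 °C; then (i-PrCO)2O, Et3N, DMAP, rt
Reagents that add atoms: isobutyric anhydride, CC(C)C(=O)OC(=O)C(C)C
Why: Ring-closing metathesis of the 1,6-diene (driven by loss of isobutene, the carbinol centre untouched) followed by DMAP-catalysed acylation of the volatile tertiary allylic alcohol in the same flask.

Step 11
Reactants: 16 tertiary allylic isobutyrate
Product: 19 2-methyl-2-[(1R)-3-methylcyclopent-2-en-1-yl]propanoic acid, via silyl ketene acetal 17 (not isolated), via trimethylsilyl ester 18 (not isolated)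
Conditions: LDA, THF, −78 °C; TMSCl, Et3N; −78 → 60 °C; then 1 M HCl
Reagents that add atoms: none
Why: Ireland–Claisen rearrangement: the ketene acetal rearranges suprafacially across the cyclopentene, so the new C22–C23 bond forms on the face the oxygen leaves, transferring the linalool stereocentre to C22 while the gem-dimethyl quaternary carbon is made.

Step 12
Reactants: 19 acid
Product: 21 1-diazo-3-methyl-3-[(1R)-3-methylcyclopent-2-en-1-yl]butan-2-one, via acid chloride 20 (not isolated)
Conditions: (COCl)2, DMF (cat.), CH2Cl2, 0 °C → rt; then CH2N2 (excess), Et2O, 0 °C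
Reagents that add atoms: diazomethane, C=[N+]=[N-]
Why: Acylation of diazomethane by the acid chloride (the second equivalent scavenges HCl) gives the α-diazoketone, carrying the future C17.

Step 13
Reactants: 21 diazoketone
Product: 22 (1S,2R,5R,8S)-4,4,8-trimethyltricyclo[3.3.0.0(2,8)]octan-3-one
Conditions: Rh2(OAc)4 (1 mol %), CH2Cl2, rt, slow addition
Reagents that add atoms: none
Why: Intramolecular cyclopropanation by the rhodium carbenoid forms the five-membered ketone ring; the tether forces C17 onto the face of C18=C19 that bears the side chain, setting C18.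

Step 14
Reactants: 22 cyclopropyl ketone
Product: 23 (3aR,6R,6aR)-6-hydroxy-3,3,6-trimethylhexahydropentalen-2(1H)-one
Conditions: aq. HClO4, THF, rt
Reagents that add atoms: water, O
Why: Acid-mediated homoconjugate addition of water cleaves the external cyclopropane bond C17–C19 (best overlap with the carbonyl, tertiary terminus); water enters at C19 opposite the departing carbon, on the convex face, giving the carbinol with OH cis to the ring-fusion hydrogens.

Step 15
Reactants: 23 hydroxy ketone
Product: 25 trimethylsilyl enol ether (C14=C17) of the 6-O-TBS ketone, via TBS ether ketone 24 (not isolated)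
Conditions: TBSOTf, 2,6-lutidine, CH2Cl2, 0 °C; then Et3N, TMSOTf, 0 °C
Reagents that add atoms: tert-butyldimethylsilyl trifluoromethanesulfonate, CC(C)(C)[Si](C)(C)OS(=O)(=O)C(F)(F)F; trimethylsilyl trifluoromethanesulfonate, C[Si](C)(C)OS(=O)(=O)C(F)(F)F
Why: Silyl triflate silylations: the tertiary alcohol is protected first, then the ketone is converted into its only possible enol ether, because the other α-carbon is quaternary.

Step 16
Reactants: 25 silyl enol ether
Product: 28 (1R,3aR,8aR)-1-(tert-butyldimethylsilyloxy)-1,4,4-trimethylhexahydroazulene-5,7(1H,6H)-dione, via dichlorocyclobutanone 26 (not isolated), via siloxycyclobutanone 27 (not isolated)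
Conditions: Cl2CHCOCl, Et3N, hexane, rt; then Zn, AcOH, i-PrOH/H2O, rt → 80 °C
Reagents that add atoms: dichloroacetyl chloride, ClC(Cl)C(Cl)=O
Why: Dichloroketene [2+2] cycloaddition to the enol ether from the convex face, zinc dechlorination and retro-aldol opening of the 2-siloxycyclobutanone insert C15 and C16 between C14 and C17, expanding the cyclopentanone to the cycloheptane-1,3-dione.

Step 17
Reactants: 28 1,3-dione
Product: 29 (1R,3aR,8aR)-1-(tert-butyldimethylsilyloxy)-7-methoxy-1,4,4-trimethyl-2,3,3a,4,8,8a-hexahydroazulen-5(1H)-one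
Conditions: MeOH, TsOH·H2O (cat.), 3 Å molecular sieves, rt
Reagents that add atoms: methanol, CO
Why: Acid-catalysed enol etherification should occur at the less hindered carbonyl C16, leaving the ketone next to the gem-dimethyl carbon, which is the regiochemistry the next step needs.

Step 18
Reactants: 13 iodide; 29 vinylogous ester
Product: 32 C14-alkylated cyclohept-14-en-16-one carrying both halves (three silyl ethers), via alkyllithium 30 (not isolated), via lithium alkoxide 31 (not isolated)
Conditions: 13, t-BuLi (2.1 equiv), Et2O, −78 °C; add 29 in THF, −78 → 0 °C; then 1 M HCl, THF, 0 °C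
Reagents that add atoms: water, O
Why: Stork–Danheiser sequence: iodine–lithium exchange, 1,2-addition of the primary alkyllithium to the vinylogous ester carbonyl C14, and acid hydrolysis with allylic transposition form the C13–C14 bond and the 3-substituted cycloheptenone.

Step 19
Reactants: 32 enone
Product: 34 C15-(dimethylaminomethyl) ketone (Mannich base, C14–H cis to the ring-fusion hydrogens), via triethylsilyl enol ether 33 (not isolated)
Conditions: RhCl(PPh3)3 (5 mol %), Et3SiH, toluene, 70 °C; then CH2=NMe2+ I−, CH2Cl2, rt; aq. NaHCO3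
Reagents that add atoms: N,N-dimethylmethyleneiminium iodide, C=[N+](C)C.[I-]
Why: Rhodium-catalysed conjugate hydrosilylation should deliver hydrogen to C14 from the convex face of the cis-fused bicycle (anti to the cyclopentane CH2 on C22), and the regiodefined enol silane then undergoes the Mannich reaction with Eschenmoser's salt at C15.

Step 20
Reactants: 34 Mannich base
Product: 36 tris-silylated α-methylidene ketone, via trimethylammonium iodide 35 (not isolated)
Conditions: MeI, CH2Cl2, rt; then DBU, rt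
Reagents that add atoms: none
Why: N-Methylation and base-induced β-elimination of trimethylamine (the Mannich-base route to α-methylene ketones) unveil the C15 methylidene group.

Step 21
Reactants: 36 tris-silyl ether
Product: 37 triol (target with C3–OH in place of C3=O)
Conditions: aq. HF (48 %), MeCN, 0 °C → rt
Reagents that add atoms: none
Why: Fluoride cleavage of all three silyl ethers under mildly acidic conditions that the α-methylene ketone and the tertiary alcohols should tolerate.

Step 22
Reactants: 37 triol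
Product: 38 CNP0316622.2
Conditions: Dess–Martin periodinane, NaHCO3, CH2Cl2, 0 °C → rt
Reagents that add atoms: none
Why: Dess–Martin oxidation of the only secondary alcohol (C3) to the ketone; the two tertiary alcohols cannot react.

**Compound list**

1 | geranyl bromide, (2E)-1-bromo-3,7-dimethylocta-2,6-diene | CC(C)=CCC/C(C)=C/CBr | starting material
2 | dimethyl (2-oxopropyl)phosphonate | COP(=O)(OC)CC(C)=O | starting material
3 | dimethyl [(5E)-6,10-dimethyl-2-oxoundeca-5,9-dien-1-yl]phosphonate | COP(=O)(OC)CC(=O)CC/C=C(\C)CCC=C(C)C | intermediate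
4 | (benzyloxy)acetaldehyde | O=CCOCc1ccccc1 | starting material
5 | (2E,7E)-1-(benzyloxy)-8,12-dimethyltrideca-2,7,11-trien-4-one | O=C(/C=C/COCc1ccccc1)CC/C=C(\C)CCC=C(C)C | intermediate
6 | (2E,7R,8R,11R)-1-(benzyloxy)-7,8:11,12-diepoxy-8,12-dimethyltridec-2-en-4-one | O=C(/C=C/COCc1ccccc1)CC[C@H]1O[C@]1(C)CC[C@H]1OC1(C)C | intermediate
7 | {[(3Z,7R,8R,11R)-1-(benzyloxy)-7,8:11,12-diepoxy-8,12-dimethyltridec-3-en-4-yl]oxy}triethylsilane | CC[Si](CC)(CC)O/C(CC[C@H]1O[C@]1(C)CC[C@H]1OC1(C)C)=C\CCOCc1ccccc1 | intermediate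
8 | 3-O-trimethylsilyl ether of 9 | c1ccccc1COCC[C@@H]1[C@@]2(C)CC[C@@H](O[Si](C)(C)C)C(C)(C)O[C@@H]2CCC1=O | intermediate (not isolated)
9 | (3R,5aR,6R,9aR)-6-[2-(benzyloxy)ethyl]-3-hydroxy-2,2,5a-trimethyl-3,4,5,5a,6,8,9,9a-octahydro-1-benzoxepin-7(2H)-one (trans-fused, side chain equatorial) | c1ccccc1COCC[C@@H]1[C@@]2(C)CC[C@@H](O)C(C)(C)O[C@@H]2CCC1=O | intermediate
10 | (3R,5aR,6R,7S,9aR)-6-[2-(benzyloxy)ethyl]-2,2,5a,7-tetramethyldecahydro-1-benzoxepine-3,7-diol | c1ccccc1COCC[C@@H]1[C@@]2(C)CC[C@@H](O)C(C)(C)O[C@@H]2CC[C@]1(C)O | intermediate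
11 | (3R,5aR,6R,7S,9aR)-6-[2-(benzyloxy)ethyl]-2,2,5a,7-tetramethyl-3,7-bis(triethylsilyloxy)decahydro-1-benzoxepine | c1ccccc1COCC[C@@H]1[C@@]2(C)CC[C@@H](O[Si](CC)(CC)CC)C(C)(C)O[C@@H]2CC[C@]1(C)O[Si](CC)(CC)CC | intermediate
12 | 2-[(3R,5aR,6R,7S,9aR)-2,2,5a,7-tetramethyl-3,7-bis(triethylsilyloxy)decahydro-1-benzoxepin-6-yl]ethanol | OCC[C@@H]1[C@@]2(C)CC[C@@H](O[Si](CC)(CC)CC)C(C)(C)O[C@@H]2CC[C@]1(C)O[Si](CC)(CC)CC | intermediate
13 | (3R,5aR,6R,7S,9aR)-6-(2-iodoethyl)-2,2,5a,7-tetramethyl-3,7-bis(triethylsilyloxy)decahydro-1-benzoxepine | ICC[C@@H]1[C@@]2(C)CC[C@@H](O[Si](CC)(CC)CC)C(C)(C)O[C@@H]2CC[C@]1(C)O[Si](CC)(CC)CC | intermediate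
14 | (S)-(+)-linalool, (3S)-3,7-dimethylocta-1,6-dien-3-ol | C=C[C@@](C)(O)CCC=C(C)C | starting material
15 | (1S)-1-methylcyclopent-2-en-1-ol | C1=C[C@@](C)(O)CC1 | intermediate (not isolated)
16 | (1S)-1-methylcyclopent-2-en-1-yl 2-methylpropanoate | C1=C[C@@](C)(OC(=O)C(C)C)CC1 | intermediate
17 | trimethylsilyl ketene acetal of 16 | C1=C[C@@](C)(OC(O[Si](C)(C)C)=C(C)C)CC1 | intermediate (not isolated)
18 | trimethylsilyl 2-methyl-2-[(1R)-3-methylcyclopent-2-en-1-yl]propanoate | CC1=C[C@@H](CC1)C(C)(C)C(=O)O[Si](C)(C)C | intermediate (not isolated)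
19 | 2-methyl-2-[(1R)-3-methylcyclopent-2-en-1-yl]propanoic acid | CC1=C[C@@H](CC1)C(C)(C)C(=O)O | intermediate
20 | 2-methyl-2-[(1R)-3-methylcyclopent-2-en-1-yl]propanoyl chloride | CC1=C[C@@H](CC1)C(C)(C)C(Cl)=O | intermediate (not isolated)
21 | 1-diazo-3-methyl-3-[(1R)-3-methylcyclopent-2-en-1-yl]butan-2-one | CC1=C[C@@H](CC1)C(C)(C)C(=O)C=[N+]=[N-] | intermediate
22 | (1S,2R,5R,8S)-4,4,8-trimethyltricyclo[3.3.0.0(2,8)]octan-3-one (cyclopropane on the face of the former side chain) | O=C1[C@@H]2[C@@H]3[C@@H](CC[C@]23C)C1(C)C | intermediate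
23 | (3aR,6R,6aR)-6-hydroxy-3,3,6-trimethylhexahydropentalen-2(1H)-one (cis-fused, OH cis to the ring-fusion H) | O=C1C[C@@H]2[C@@H](CC[C@@]2(C)O)C1(C)C | intermediate
24 | (3aR,6R,6aR)-6-(tert-butyldimethylsilyloxy)-3,3,6-trimethylhexahydropentalen-2(1H)-one | O=C1C[C@@H]2[C@@H](CC[C@@]2(C)O[Si](C)(C)C(C)(C)C)C1(C)C | intermediate (not isolated)
25 | tert-butyldimethyl{[(1R,3aR,6aS)-1,4,4-trimethyl-5-(trimethylsilyloxy)-1,2,3,3a,4,6a-hexahydropentalen-1-yl]oxy}silane | C[Si](C)(C)OC1=C[C@@H]2[C@@H](CC[C@@]2(C)O[Si](C)(C)C(C)(C)C)C1(C)C | intermediate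
26 | convex-face dichloroketene [2+2] adduct of 25 (CCl2 on the siloxy carbon C14, C=O on C17) | C[Si](C)(C)O[C@@]12C(Cl)(Cl)C(=O)[C@@H]1[C@@H]1[C@@H](CC[C@@]1(C)O[Si](C)(C)C(C)(C)C)C2(C)C | intermediate (not isolated)
27 | dechlorinated siloxycyclobutanone from 26 | C[Si](C)(C)O[C@@]12CC(=O)[C@@H]1[C@@H]1[C@@H](CC[C@@]1(C)O[Si](C)(C)C(C)(C)C)C2(C)C | intermediate (not isolated)
28 | (1R,3aR,8aR)-1-(tert-butyldimethylsilyloxy)-1,4,4-trimethylhexahydroazulene-5,7(1H,6H)-dione | O=C1CC(=O)C[C@@H]2[C@@H](CC[C@@]2(C)O[Si](C)(C)C(C)(C)C)C1(C)C | intermediate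
29 | (1R,3aR,8aR)-1-(tert-butyldimethylsilyloxy)-7-methoxy-1,4,4-trimethyl-2,3,3a,4,8,8a-hexahydroazulen-5(1H)-one | O=C1C=C(OC)C[C@@H]2[C@@H](CC[C@@]2(C)O[Si](C)(C)C(C)(C)C)C1(C)C | intermediate
30 | primary alkyllithium from 13 (Li in place of I) | [Li]CC[C@@H]1[C@@]2(C)CC[C@@H](O[Si](CC)(CC)CC)C(C)(C)O[C@@H]2CC[C@]1(C)O[Si](CC)(CC)CC | intermediate (not isolated)
31 | lithium alkoxide from 1,2-addition of 30 to the C14 carbonyl of 29 (new carbinol centre undefined) | [Li]OC1(CC[C@@H]2[C@@]3(C)CC[C@@H](O[Si](CC)(CC)CC)C(C)(C)O[C@@H]3CC[C@]2(C)O[Si](CC)(CC)CC)C=C(OC)C[C@@H]2[C@@H](CC[C@@]2(C)O[Si](C)(C)C(C)(C)C)C1(C)C | intermediate (not isolated)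
32 | (1R,3aR,8aR)-1-(tert-butyldimethylsilyloxy)-1,4,4-trimethyl-5-{2-[(3R,5aR,6R,7S,9aR)-2,2,5a,7-tetramethyl-3,7-bis(triethylsilyloxy)decahydro-1-benzoxepin-6-yl]ethyl}-2,3,3a,4,8,8a-hexahydroazulen-7(1H)-one | C1(CC[C@@H]2[C@@]3(C)CC[C@@H](O[Si](CC)(CC)CC)C(C)(C)O[C@@H]3CC[C@]2(C)O[Si](CC)(CC)CC)=CC(=O)C[C@@H]2[C@@H](CC[C@@]2(C)O[Si](C)(C)C(C)(C)C)C1(C)C | intermediate
33 | triethylsilyl enol ether (C16=C15) from 1,4-hydrosilylation of 32, C14–H cis to the ring-fusion hydrogens | C1=C(O[Si](CC)(CC)CC)C[C@@H]2[C@@H](CC[C@@]2(C)O[Si](C)(C)C(C)(C)C)C(C)(C)[C@H]1CC[C@@H]1[C@@]2(C)CC[C@@H](O[Si](CC)(CC)CC)C(C)(C)O[C@@H]2CC[C@]1(C)O[Si](CC)(CC)CC | intermediate (not isolated)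
34 | saturated C16 ketone bearing CH2NMe2 at C15 (C15 undefined), three silyl ethers | CN(C)CC1C(=O)C[C@@H]2[C@@H](CC[C@@]2(C)O[Si](C)(C)C(C)(C)C)C(C)(C)[C@H]1CC[C@@H]1[C@@]2(C)CC[C@@H](O[Si](CC)(CC)CC)C(C)(C)O[C@@H]2CC[C@]1(C)O[Si](CC)(CC)CC | intermediate
35 | trimethylammonium iodide from N-methylation of 34 | [I-].C[N+](C)(C)CC1C(=O)C[C@@H]2[C@@H](CC[C@@]2(C)O[Si](C)(C)C(C)(C)C)C(C)(C)[C@H]1CC[C@@H]1[C@@]2(C)CC[C@@H](O[Si](CC)(CC)CC)C(C)(C)O[C@@H]2CC[C@]1(C)O[Si](CC)(CC)CC | intermediate (not isolated)
36 | target skeleton with C15=CH2 and C16=O, C19–OTBS, C10–OTES, C3–OTES | C=C1C(=O)C[C@@H]2[C@@H](CC[C@@]2(C)O[Si](C)(C)C(C)(C)C)C(C)(C)[C@H]1CC[C@@H]1[C@@]2(C)CC[C@@H](O[Si](CC)(CC)CC)C(C)(C)O[C@@H]2CC[C@]1(C)O[Si](CC)(CC)CC | intermediate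
37 | triol: the target with (3R)-C3–OH in place of the C3 ketone | C=C1C(=O)C[C@@H]2[C@@H](CC[C@@]2(C)O)C(C)(C)[C@H]1CC[C@@H]1[C@@]2(C)CC[C@@H](O)C(C)(C)O[C@@H]2CC[C@]1(C)O | intermediate
38 | CNP0316622.2 | C=C1C(=O)C[C@@H]2[C@@H](CC[C@@]2(C)O)C(C)(C)[C@H]1CC[C@@H]1[C@@]2(C)CCC(=O)C(C)(C)O[C@@H]2CC[C@]1(C)O | target

**Totals and risks**

Total step count: 22. Longest linear sequence: 14 steps (steps 1–9, then 18–22).

Step 5. What may go wrong: exo-mode opening of either epoxide (tetrahydrofuran or tetrahydropyran ethers instead of the oxepane), or loss of the enol ether by protodesilylation or O-silyl transfer before the C–C bond forms. Fallback, setting out from 7 and returning at 9: the enol ether is exchanged for a carbon-bound terminator. CsF and PhNTf2 convert 7 into the (Z)-enol triflate F1 with retention of geometry. Pd(PPh3)4-catalysed coupling with Me3SiCH2ZnCl gives the (Z)-allylsilane F2. The same TMSOTf/hindered-pyridine cascade, now terminated by the allylsilane (C11 attacks C6, silicon leaves from the CH2 group), gives the C10-methylidene bicycle F3. Ozonolysis (O3, then Me2S) gives 8, and K2CO3/MeOH gives 9.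

Step 16. What may go wrong: C-acylation of the crowded enol ether without closure of the four-membered ring (three contiguous fully substituted carbons), or opening of the siloxycyclobutanone without ring expansion. Fallback, setting out from 24 (isolated after the first silylation of step 15) and returning at 32: the ring is enlarged one carbon at a time and the union is changed. TMSCHN2/BF3·OEt2 inserts a methylene on the CH2 side of the ketone to give the cis-hydrindanone F4. LDA/TMSCl gives its enol ether F5, and Et2Zn/CH2I2 the siloxycyclopropane F6. FeCl3 in DMF opens F6 to the β-chloro ketone F7, and NaOAc/MeOH eliminates HCl to give the cycloheptenone F8 (C14 ketone, C15=C16). Alkyllithium 30 (with CeCl3) adds 1,2 to F8 to give the tertiary allylic alcohol F9. Oxidative 1,3-transposition with pyridinium chlorochromate, C5H5NH[CrO3Cl], then gives 32.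

Step 19. What may go wrong: slow hydride transfer to the β-carbon flanked by the quaternary C23, competing 1,2-reduction, or poor facial selectivity at C14. Fallback, setting out from 32 and returning at 34: dissolving-metal reduction (Li, NH3/THF, t-BuOH 1 equiv, −78 °C) with trapping of the regiodefined lithium enolate by TMSCl/Et3N gives the trimethylsilyl enol ether F10, in which the C14 hydrogen is set by protonation of the β-carbanion and not by hydride approach. Eschenmoser's salt then converts F10 into 34.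

**Further compounds**

F1 | step 5 | (3Z,7R,8R,11R)-1-(benzyloxy)-7,8:11,12-diepoxy-8,12-dimethyltridec-3-en-4-yl trifluoromethanesulfonate | O=S(=O)(O/C(CC[C@H]1O[C@]1(C)CC[C@H]1OC1(C)C)=C\CCOCc1ccccc1)C(F)(F)F
F2 | step 5 | (Z)-allylsilane: F1 with CH2SiMe3 in place of the triflate | C[Si](C)(C)C/C(CC[C@H]1O[C@]1(C)CC[C@H]1OC1(C)C)=C\CCOCc1ccccc1
F3 | step 5 | 7-methylidene analogue of 8 (C=CH2 in place of C=O, same configuration) | c1ccccc1COCC[C@@H]1[C@@]2(C)CC[C@@H](O[Si](C)(C)C)C(C)(C)O[C@@H]2CCC1=C
F4 | step 16 | (1R,3aR,7aR)-1-(tert-butyldimethylsilyloxy)-1,4,4-trimethyloctahydro-5H-inden-5-one | O=C1CC[C@@H]2[C@@H](CC[C@@]2(C)O[Si](C)(C)C(C)(C)C)C1(C)C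
F5 | step 16 | trimethylsilyl enol ether of F4 | C[Si](C)(C)OC1=CC[C@@H]2[C@@H](CC[C@@]2(C)O[Si](C)(C)C(C)(C)C)C1(C)C
F6 | step 16 | siloxycyclopropane from F5 (new ring-fusion centres undefined) | C[Si](C)(C)OC12CC1C[C@@H]1[C@@H](CC[C@@]1(C)O[Si](C)(C)C(C)(C)C)C2(C)C
F7 | step 16 | ring-expanded β-chloro cycloheptanone (C16–Cl, undefined) | O=C1CC(Cl)C[C@@H]2[C@@H](CC[C@@]2(C)O[Si](C)(C)C(C)(C)C)C1(C)C
F8 | step 16 | (1R,3aR,8aR)-1-(tert-butyldimethylsilyloxy)-1,4,4-trimethyl-2,3,3a,4,8,8a-hexahydroazulen-5(1H)-one | O=C1C=CC[C@@H]2[C@@H](CC[C@@]2(C)O[Si](C)(C)C(C)(C)C)C1(C)C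
F9 | step 16 | tertiary allylic alcohol from 1,2-addition of 30 to F8 (carbinol centre undefined) | OC1(CC[C@@H]2[C@@]3(C)CC[C@@H](O[Si](CC)(CC)CC)C(C)(C)O[C@@H]3CC[C@]2(C)O[Si](CC)(CC)CC)C=CC[C@@H]2[C@@H](CC[C@@]2(C)O[Si](C)(C)C(C)(C)C)C1(C)C
F10 | step 19 | trimethylsilyl analogue of 33 | C1=C(O[Si](C)(C)C)C[C@@H]2[C@@H](CC[C@@]2(C)O[Si](C)(C)C(C)(C)C)C(C)(C)[C@H]1CC[C@@H]1[C@@]2(C)CC[C@@H](O[Si](CC)(CC)CC)C(C)(C)O[C@@H]2CC[C@]1(C)O[Si](CC)(CC)CC
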